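(The data were generated by integration with made-up constants; scatter was added.)

The ratio of the last dawn reading of G to the first, 9% to 33%, is what I judge the next run by: G is highest at the first reading and lower at the last, in the summer and spring runs too. The next run should therefore give a molecule of G a better chance of reaching the end. Over the 12.5 min between those two readings, the ratio means a fall of 0.104 min⁻¹, a reading that carries the scatter.

all flasks: Q 1.2 M

| flask | X | remark | time |
|---|---|---|---|
| dawn | 2.4 M | run made earlier |  |
| summer | 1.2 M | run made earlier |  |
| spring | 1.8 M | run made earlier |  |
| west | 2.40 M | a closed flask charged with all of it at once and left for 15 min | 15 min |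
| south-west | 2.40 M | a single well-mixed tank run continuously and read at steady state, 75.0 min in it on average |  |
| north | 2.40 M (fed, over 12.0 min) | all but X at the start; X goes in evenly over 12.0 min, the run ends at 15 min | 15 min |
| north-west | 2.40 M | a single well-mixed tank run continuously and read at steady state, 15 min in it on average |  |

| run | time / min | G / % |
|---|---|---|
| dawn | 2.50 | 33 |
| dawn | 5.00 | 28 |
| dawn | 8.00 | 20 |
| dawn | 10.0 | 14 |
| dawn | 12.0 | 15 |
| dawn | 15.0 | 9 |
| summer | 3.00 | 19 |
| summer | 6.00 | 15 |
| summer | 10.0 | 10 |
| summer | 12.0 | 9 |
| summer | 15.0 | 6 |
| summer | 20.0 | 4 |
| spring | 1.33 | 34 |
| spring | 4.00 | 22 |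
| spring | 6.00 | 17 |
| spring | 10.0 | 13 |
| spring | 15.0 | 9 |
| spring | 20.0 | 9 |

(standard deviation of a reading: 2 percentage points)

1. the set-up with the highest amount of G at the outlet or at the end, in percent of the Q put in ("none" if the first two lie within 2 percentage points) (west / south-west / north / north-west / none)
2. amount of G at the outlet or at the end, in percent of the Q put in, west
3. amount of G at the outlet or at the end, in percent of the Q put in, south-west
4. amount of G at the outlet or at the end, in percent of the Q put in, north
5. amount of G at the outlet or at the end, in percent of the Q put in, north-west

- the stated concentrations are those of everything mixed, before any reaction; amounts are the same in each set-up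
- the numbers in the tables scatter with a standard deviation of 2 percentage points
- the feed brings no volume worth counting
- the earlier runs were made in a closed, stirred flask

I follow one G molecule formed early and lost at that fall. In the closed west flask it must last the 15 min, and its chance is the exponential of minus fall times time, 21.0%. In the north-west tank the same mean stay (residence time) sets up a fork between leaving and being lost. The chance of leaving first is the leaving rate, one over the stay, divided by the sum of that rate and the fall, 39.1%, which is more than in the flask. I carry their quotient, 1.86: the survival ratio, a G molecule's chance in the tank over its chance in the closed flask at equal time.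

On the dawn reading at 15.0 min, that ratio puts north-west near 16.7%. The long south-west stay of 75.0 min gives a chance of 11.4%, which is 0.543 of the flask's, so I leave that tank out. I charge north-west next. This reckoning does not price the north dosing, so north waits.

The forecast gives west 10%, south-west 6.5%, north 20% and north-west 19%, with best none: “North and north-west are too close to separate”. Its north-west stands above mine.

The set-ups give west 10.8%, south-west 10.4%, north 13.0% and north-west 18.9%, so the highest is north-west.

    Q + X ⇌ G + E (K = 0.440, k = 0.00690 M⁻¹ s⁻¹)
    2 Q → D (k = 5.38 × 10⁻⁶ M⁻¹ s⁻¹)
    Q + G → J (k = 0.00807 M⁻¹ s⁻¹)

North-west over west is 1.75 against the survival ratio of 1.86, but south-west over west is 0.963 where the same reckoning gave 0.543. Part of the south-west answer lies in two steps acting together: striking Q + G to J lifts south-west to 53.5% and striking the back reaction lifts it to 43.2%.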